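## Retrosynthetic overview

1. Rings are formed in the order oxolane → γ-lactone → 14-membered carbocycle. The macrocycle is not closed at the C2=C3 alkene but at C16–C17, by C-acylation of an allyl sulfone carbanion with a thioester, followed by SmI2 desulfonylation.
2. Key strategy: one S-ethyl thioacetate unit is the linchpin. Its α-carbon (C15) is a nucleophile twice (chelation-controlled Mukaiyama aldol to the C12 aldehyde, then a copper–bis(oxazoline)-catalysed Mukaiyama aldol to methyl pyruvate that sets C14 and C15 and delivers the lactone). Its carbonyl (C16) is then the electrophile for ring closure.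
3. C3–C4 comes from a B-alkyl Suzuki coupling with an (E)-iodoalkene made by Negishi carboalumination, so the alkene geometry is fixed early and only carried.
4. The oxolane with C10/C11 comes from Sharpless epoxidation of a (Z)-allylic alcohol and 5-exo opening by C7–OH; C6/C7 come from a Brown (Z)-crotylation of a neryl acetate-derived aldehyde.

Assumption: atom labels C1–C17 follow the carbon order of the target SMILES (C1 vinylic methyl, C2=C3 alkene, C6 CHMe, C7 and C10 oxolane carbons, C11 carbinol, C12 lactone CH–O, C13 lactone C=O, C14 C(OH)Me, C15 lactone CH, C16 ketone, C17 CH2).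

## Route

Step 1
Reactants: 1 propargyl alcohol
Product: 3 (E)-3-iodo-2-methylprop-2-en-1-ol, via alkenylalane 2 (not isolated)
Conditions: AlMe3 (3 equiv), Cp2ZrCl2 (25 mol %), CH2Cl2, 0 → 23 °C; then I2, THF, −30 → 0 °C
Reagents that add atoms: trimethylaluminium, C[Al](C)C; iodine, [I][I]
Why: Negishi zirconium-catalysed carboalumination adds Me and Al syn across the alkyne with Me on the internal carbon, and iodinolysis of the C–Al bond with retention gives the (E)-iodoalkene that becomes the C2=C3 alkene.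

Step 2
Reactants: 3 (E)-3-iodo-2-methylprop-2-en-1-ol
Product: 5 [(E)-3-iodo-2-methylprop-2-en-1-yl]sulfonylbenzene, via allylic mesylate 4 (not isolated)
Conditions: MsCl, Et3N, CH2Cl2, 0 °C; then PhSO2Na, DMF, 23 °C
Reagents that add atoms: sodium benzenesulfinate, [Na+].[O-]S(=O)c1ccccc1
Why: SN2 displacement of the primary allylic mesylate by the soft sulfur of the sulfinate (S-alkylation) gives the allyl sulfone without touching the alkene geometry.

Step 3
Reactants: 6 S-ethyl thioacetate
Product: 7 silyl ketene thioacetal [1-(ethylsulfanyl)ethenyl]oxy(trimethyl)silane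
Conditions: LiN(iPr)2, THF, −78 °C; TMSCl
Reagents that add atoms: chlorotrimethylsilane, C[Si](C)(C)Cl
Why: O-silylation of the lithium thioester enolate gives the Mukaiyama donor.

Step 4
Reactants: 8 neryl acetate
Product: 9 (2Z)-3-methyl-6-oxohex-2-en-1-yl acetate
Conditions: O3 (1.0 equiv), CH2Cl2–MeOH, −78 °C; then Me2S
Reagents that add atoms: ozone, [O-][O+]=O
Why: chemoselective ozonolysis of the remote, more electron-rich trisubstituted alkene, the other alkene being deactivated by the allylic acetate.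

Step 5
Reactants: 9 (2Z)-3-methyl-6-oxohex-2-en-1-yl acetate
Product: 12 (2Z,6R,7R)-3,7-dimethylnona-2,8-diene-1,6-diol, via borinate ester 10 (not isolated), via hydroxy acetate 11 (not isolated)
Conditions: cis-2-butene, KOtBu, nBuLi, THF, −45 °C; (−)-Ipc2BOMe [from (+)-α-pinene], −78 °C; BF3·OEt2; then 9, −78 °C; then 3 M NaOH, 30% H2O2, 50 °C
Reagents that add atoms: cis-2-butene, C/C=C\C
Why: Brown (Z)-crotylboration through a chair Zimmerman–Traxler transition state gives the syn relation of C6-Me and C7-OH, the isopinocampheyl groups direct attack to the si face of the aldehyde (C7 R, C6 R), and the basic peroxide work-up also saponifies the acetate.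

Step 6
Reactants: 12 (2Z,6R,7R)-3,7-dimethylnona-2,8-diene-1,6-diol
Product: 14 oxolane diol (1R)-1-{(2R,5R)-5-[(2R)-but-3-en-2-yl]-2-methyloxolan-2-yl}ethane-1,2-diol, via epoxy diol 13 (not isolated)
Conditions: Ti(OiPr)4 (20 mol %), D-(−)-diethyl tartrate (24 mol %), tBuOOH, 4 Å sieves, CH2Cl2, −20 °C; then CSA (20 mol %), 0 °C
Reagents that add atoms: tert-butyl hydroperoxide, CC(C)(C)OO
Why: Sharpless asymmetric epoxidation of the (Z)-allylic alcohol with the D-tartrate gives the (2R,3S)-epoxide, and acid-catalysed 5-exo opening at the tertiary carbon by C7–OH with inversion sets C10 (R) and leaves C11–OH (R).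

Step 7
Reactants: 14 oxolane diol
Product: 15 PMP acetal (4R)-4-{(2R,5R)-5-[(2R)-but-3-en-2-yl]-2-methyloxolan-2-yl}-2-(4-methoxyphenyl)-1,3-dioxolane
Conditions: 4-MeOC6H4CH(OMe)2, PPTS (cat.), CH2Cl2, 23 °C
Reagents that add atoms: 4-methoxybenzaldehyde dimethyl acetal, COC(OC)c1ccc(OC)cc1
Why: acid-catalysed transacetalisation ties the C11/C12 diol into a dioxolane (acetal carbon epimers are inconsequential).

Step 8
Reactants: 15 PMP acetal; 5 [(E)-3-iodo-2-methylprop-2-en-1-yl]sulfonylbenzene
Product: 17 sulfone acetal (C3–C4 coupled; see list), via B-alkyl-9-BBN adduct 16 (not isolated)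
Conditions: 9-BBN, THF, 23 °C; then 5, Pd(dppf)Cl2 (5 mol %), AsPh3 (10 mol %), K3PO4 (3 M aq), DMF, 23 °C
Reagents that add atoms: none
Why: anti-Markovnikov hydroboration of the terminal alkene followed by B-alkyl Suzuki–Miyaura coupling, which proceeds with retention of the iodoalkene geometry and so installs the (E)-C2=C3 alkene.

Step 9
Reactants: 17 sulfone acetal
Product: 18 C11-O-PMB primary alcohol (see list)
Conditions: iBu2AlH, CH2Cl2, −78 → 0 °C
Reagents that add atoms: none
Why: regioselective reductive acetal opening, in which aluminium binds the less hindered primary oxygen and hydride delivery leaves the PMB ether on the hindered C11 oxygen.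

Step 10
Reactants: 18 C11-O-PMB primary alcohol
Product: 19 C11-O-PMB aldehyde (see list)
Conditions: Dess–Martin periodinane, CH2Cl2, 23 °C
Reagents that add atoms: none
Why: Dess–Martin oxidation gives the α-alkoxy aldehyde without epimerising C11.

Step 11
Reactants: 19 C11-O-PMB aldehyde; 7 silyl ketene thioacetal
Product: 20 β-hydroxy thioester (see list)
Conditions: MgBr2·OEt2 (3 equiv), CH2Cl2, −78 → −30 °C; 1 M HCl work-up
Reagents that add atoms: none
Why: chelation-controlled Mukaiyama aldol, in which magnesium bridges the aldehyde and C11–OPMB oxygens and the nucleophile adds anti to the bulky oxolanyl group, giving the syn C11/C12 relation (C12 S).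

Step 12
Reactants: 20 β-hydroxy thioester
Product: 21 bis-silyl ketene thioacetal (see list)
Conditions: TMSOTf (2.6 equiv), Et3N (3 equiv), Et2O, 0 → 23 °C
Reagents that add atoms: trimethylsilyl trifluoromethanesulfonate, C[Si](C)(C)OS(=O)(=O)C(F)(F)F
Why: silylation of C12–OH and soft enolisation of the thioester (carbonyl activation by the silyl triflate, deprotonation by the amine), conditions too weak to touch the sulfone α-CH2.

Step 13
Reactants: 21 bis-silyl ketene thioacetal; 22 methyl pyruvate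
Product: 25 lactone thioester (see list), via bis-silyl aldol adduct 23 (not isolated), via dihydroxy ester 24 (not isolated)
Conditions: Cu(OTf)2 (15 mol %), (S,S)-tBu-box (17 mol %), THF, −78 → −40 °C; then 1 M HCl, THF, 23 °C
Reagents that add atoms: none
Why: copper–bis(oxazoline)-catalysed Mukaiyama aldol to bidentate-bound methyl pyruvate, in which the catalyst exposes the si face of the ketone (C14 S) and the open syn-selective transition state sets C15 (S) relative to C14, after which acid removes both silyl groups and C12–OH closes the γ-lactone with loss of methanol.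

Step 14
Reactants: 25 lactone thioester
Product: 28 macrocyclic β-keto sulfone (see list), via lactone silyl ether 26 (not isolated), via macrocyclic silyl ether 27 (not isolated)
Conditions: MeC(OSiMe3)=NSiMe3 (BSA), MeCN, 50 °C, evaporate; LiN(SiMe3)2 (2.5 equiv), THF (1 mM), −78 → −30 °C; then 1 M HCl, THF, 0 °C
Reagents that add atoms: none
Why: Claisen-type (Dieckmann-like) macrocyclisation, in which the unhindered allylic sulfone is deprotonated kinetically, its α-carbon (C17) acylates the thioester (a better acyl donor than the hindered lactone), and deprotonation of the β-keto sulfone formed makes ring closure irreversible.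

Step 15
Reactants: 28 macrocyclic β-keto sulfone
Product: 29 C11-O-PMB ether of the target
Conditions: SmI2 (3 equiv), THF–MeOH, −78 °C
Reagents that add atoms: none
Why: reductive desulfonylation of a β-keto sulfone by SmI2, in which the samarium dienolate is protonated kinetically at the α-carbon (C17) to give the β,γ-unsaturated ketone without moving the (E)-alkene.

Step 16
Reactants: 29 C11-O-PMB ether of the target
Product: 30 target CNP0264573.3
Conditions: DDQ, CH2Cl2–pH 7 buffer, 0 °C
Reagents that add atoms: none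
Why: oxidative PMB ether cleavage by DDQ (benzylic hydride abstraction, then hydrolysis of the oxocarbenium ion) under neutral conditions that leave the β,γ-unsaturated ketone, lactone and C15 untouched.

## Compound list

In the list below, R* stands for the side chain (2R,5R)-2-methyl-5-[(2R,5E)-6-methyl-7-(phenylsulfonyl)hept-5-en-2-yl]oxolan-2-yl.

1 | prop-2-yn-1-ol (propargyl alcohol) | C#CCO | starting material
2 | alkenylalane, dimethyl[(E)-3-(dimethylalumanyloxy)-2-methylprop-1-en-1-yl]alumane | C/C(=C\[Al](C)C)CO[Al](C)C | intermediate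
3 | (E)-3-iodo-2-methylprop-2-en-1-ol | C/C(=C\I)CO | intermediate
4 | allylic mesylate, (E)-3-iodo-2-methylprop-2-en-1-yl methanesulfonate | C/C(=C\I)COS(C)(=O)=O | intermediate
5 | [(E)-3-iodo-2-methylprop-2-en-1-yl]sulfonylbenzene | C/C(=C\I)CS(=O)(=O)c1ccccc1 | intermediate
6 | S-ethyl ethanethioate (S-ethyl thioacetate) | CC(=O)SCC | starting material
7 | silyl ketene thioacetal, [1-(ethylsulfanyl)ethenyl]oxy(trimethyl)silane | C=C(O[Si](C)(C)C)SCC | intermediate
8 | neryl acetate, (2Z)-3,7-dimethylocta-2,6-dien-1-yl acetate | CC(C)=CCC/C(C)=C\COC(C)=O | starting material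
9 | (2Z)-3-methyl-6-oxohex-2-en-1-yl acetate | O=CCC/C(C)=C\COC(C)=O | intermediate
10 | borinate ester, (2Z,6R,7R)-6-[bis(isopinocampheyl)boranyloxy]-3,7-dimethylnona-2,8-dien-1-yl acetate (isopinocampheyl from (+)-α-pinene) | C=C[C@@H](C)[C@H](OB([C@@H]1C[C@@H]2C[C@H]([C@H]1C)C2(C)C)[C@@H]1C[C@@H]2C[C@H]([C@H]1C)C2(C)C)CC/C(C)=C\COC(C)=O | intermediate
11 | hydroxy acetate, (2Z,6R,7R)-6-hydroxy-3,7-dimethylnona-2,8-dien-1-yl acetate | C=C[C@@H](C)[C@H](O)CC/C(C)=C\COC(C)=O | intermediate
12 | (2Z,6R,7R)-3,7-dimethylnona-2,8-diene-1,6-diol | C=C[C@@H](C)[C@H](O)CC/C(C)=C\CO | intermediate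
13 | epoxy diol, {(2R,3S)-3-[(3R,4R)-3-hydroxy-4-methylhex-5-en-1-yl]-3-methyloxiran-2-yl}methanol | C=C[C@@H](C)[C@H](O)CC[C@]1(C)O[C@@H]1CO | intermediate
14 | oxolane diol, (1R)-1-{(2R,5R)-5-[(2R)-but-3-en-2-yl]-2-methyloxolan-2-yl}ethane-1,2-diol | C=C[C@@H](C)[C@H]1CC[C@@](C)(O1)[C@H](O)CO | intermediate
15 | PMP acetal, (4R)-4-{(2R,5R)-5-[(2R)-but-3-en-2-yl]-2-methyloxolan-2-yl}-2-(4-methoxyphenyl)-1,3-dioxolane (acetal carbon: both epimers) | C=C[C@@H](C)[C@H]1CC[C@@](C)(O1)[C@H]1COC(c2ccc(OC)cc2)O1 | intermediate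
16 | B-alkyl-9-BBN adduct, 9-[(3R)-3-{(2R,5R)-5-[(4R)-2-(4-methoxyphenyl)-1,3-dioxolan-4-yl]-5-methyloxolan-2-yl}butyl]-9-borabicyclo[3.3.1]nonane | B1(C2CCCC1CCC2)CC[C@@H](C)[C@H]1CC[C@@](C)(O1)[C@H]1COC(c2ccc(OC)cc2)O1 | intermediate
17 | sulfone acetal, (4R)-2-(4-methoxyphenyl)-4-R*-1,3-dioxolane | C/C(=C\CC[C@@H](C)[C@H]1CC[C@@](C)(O1)[C@H]1COC(c2ccc(OC)cc2)O1)CS(=O)(=O)c1ccccc1 | intermediate
18 | C11-O-PMB primary alcohol, (2R)-2-[(4-methoxyphenyl)methoxy]-2-R*-ethan-1-ol | C/C(=C\CC[C@@H](C)[C@H]1CC[C@@](C)(O1)[C@@H](CO)OCc1ccc(OC)cc1)CS(=O)(=O)c1ccccc1 | intermediate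
19 | C11-O-PMB aldehyde, (2S)-2-[(4-methoxyphenyl)methoxy]-2-R*-acetaldehyde | C/C(=C\CC[C@@H](C)[C@H]1CC[C@@](C)(O1)[C@@H](C=O)OCc1ccc(OC)cc1)CS(=O)(=O)c1ccccc1 | intermediate
20 | β-hydroxy thioester, S-ethyl (3S,4R)-3-hydroxy-4-[(4-methoxyphenyl)methoxy]-4-R*-butanethioate | C/C(=C\CC[C@@H](C)[C@H]1CC[C@@](C)(O1)[C@H](OCc1ccc(OC)cc1)[C@@H](O)CC(=O)SCC)CS(=O)(=O)c1ccccc1 | intermediate
21 | bis-silyl ketene thioacetal, (3S,4R)-1-(ethylsulfanyl)-4-[(4-methoxyphenyl)methoxy]-4-R*-1,3-bis(trimethylsilyloxy)but-1-ene (enol geometry not defined) | C/C(=C\CC[C@@H](C)[C@H]1CC[C@@](C)(O1)[C@H](OCc1ccc(OC)cc1)[C@@H](O[Si](C)(C)C)C=C(O[Si](C)(C)C)SCC)CS(=O)(=O)c1ccccc1 | intermediate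
22 | methyl 2-oxopropanoate (methyl pyruvate) | CC(=O)C(=O)OC | starting material
23 | bis-silyl aldol adduct, methyl (2S,3S,4S,5R)-3-[(ethylsulfanyl)carbonyl]-5-[(4-methoxyphenyl)methoxy]-2-methyl-5-R*-2,4-bis(trimethylsilyloxy)pentanoate | C/C(=C\CC[C@@H](C)[C@H]1CC[C@@](C)(O1)[C@H](OCc1ccc(OC)cc1)[C@@H](O[Si](C)(C)C)[C@H](C(=O)SCC)[C@](C)(O[Si](C)(C)C)C(=O)OC)CS(=O)(=O)c1ccccc1 | intermediate
24 | dihydroxy ester, methyl (2S,3S,4S,5R)-3-[(ethylsulfanyl)carbonyl]-2,4-dihydroxy-5-[(4-methoxyphenyl)methoxy]-2-methyl-5-R*-pentanoate | C/C(=C\CC[C@@H](C)[C@H]1CC[C@@](C)(O1)[C@H](OCc1ccc(OC)cc1)[C@@H](O)[C@H](C(=O)SCC)[C@](C)(O)C(=O)OC)CS(=O)(=O)c1ccccc1 | intermediate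
25 | lactone thioester, S-ethyl (2S,3S,4S)-4-hydroxy-2-{(R)-[(4-methoxyphenyl)methoxy](R*)methyl}-4-methyl-5-oxooxolane-3-carbothioate | C/C(=C\CC[C@@H](C)[C@H]1CC[C@@](C)(O1)[C@H](OCc1ccc(OC)cc1)[C@H]1OC(=O)[C@@](C)(O)[C@H]1C(=O)SCC)CS(=O)(=O)c1ccccc1 | intermediate
26 | lactone silyl ether, C14-O-trimethylsilyl ether of 25 | C/C(=C\CC[C@@H](C)[C@H]1CC[C@@](C)(O1)[C@H](OCc1ccc(OC)cc1)[C@H]1OC(=O)[C@@](C)(O[Si](C)(C)C)[C@H]1C(=O)SCC)CS(=O)(=O)c1ccccc1 | intermediate
27 | macrocyclic silyl ether, 17-(phenylsulfonyl) C11-O-PMB C14-O-trimethylsilyl derivative of 30 (C17 epimers) | C/C1=C\CC[C@@H](C)[C@H]2CC[C@@](C)(O2)[C@H](OCc3ccc(OC)cc3)[C@H]2OC(=O)[C@@](C)(O[Si](C)(C)C)[C@H]2C(=O)C1S(=O)(=O)c1ccccc1 | intermediate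
28 | macrocyclic β-keto sulfone, 17-(phenylsulfonyl) C11-O-PMB derivative of 30 (C17 epimers) | C/C1=C\CC[C@@H](C)[C@H]2CC[C@@](C)(O2)[C@H](OCc3ccc(OC)cc3)[C@H]2OC(=O)[C@@](C)(O)[C@H]2C(=O)C1S(=O)(=O)c1ccccc1 | intermediate
29 | C11-O-(4-methoxybenzyl) ether of 30 | C/C1=C\CC[C@@H](C)[C@H]2CC[C@@](C)(O2)[C@H](OCc3ccc(OC)cc3)[C@H]2OC(=O)[C@@](C)(O)[C@H]2C(=O)C1 | intermediate
30 | CNP0264573.3, (3S,3aS,6E,10R,11R,14R,15R,15aS)-3,15-dihydroxy-3,6,10,14-tetramethyl-11,14-epoxy-dodecahydrocyclotetradeca[b]furan-2,4-dione (C6R, C7R, C10R, C11R, C12S, C14S, C15S, 2E in the labels used here) | C/C1=C\CC[C@@H](C)[C@H]2CC[C@@](C)(O2)[C@H](O)[C@H]2OC(=O)[C@@](C)(O)[C@H]2C(=O)C1 | target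

## Step count and risks

Total steps: 16. Longest linear sequence: 13 steps (steps 4–16, from neryl acetate 8); steps 1–2 and step 3 make the two side fragments.

Three steps most likely to fail:

**Step 13 (pyruvate aldol on the hindered, chiral enolsilane 21).** The nucleophile is bulkier than the simple enolsilanes this catalysis is known for, and the C12 stereocentre may oppose the catalyst at C15.

**Step 14 (macrocyclisation by sulfone carbanion acylation).** The thioester is hindered, and proton transfer from C15–H could compete with ring closure and epimerise C15. Fallback: close the ring by carbonyl addition instead of acyl substitution. It sets out from the lactone silyl ether 26. Fukuyama reduction (Et3SiH, palladium on carbon, acetone) gives the C16 aldehyde F1. LiN(SiMe3)2 at high dilution adds the sulfone carbanion to the aldehyde to give the macrocyclic β-hydroxy sulfone F2. Dess–Martin oxidation then returns to the route at 27, which the acid work-up of step 14 converts into 28.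

**Step 12 (soft enolisation of the β-silyloxy thioester beside an acidic allyl sulfone).** Possible failures are β-elimination of the silyloxy group or incomplete enolisation. Fallback: do not make an enolsilane at all. It sets out from 20. TiCl4 and iPr2NEt enolise the thioester directly as a titanium enolate chelated to the C12 alkoxide (the sulfone is not activated). Methyl pyruvate 22 is added to this enolate, which reacts anti to the chelated C12–O (Fráter–Seebach-type facial control at C15). This comes back to the route at the dihydroxy ester 24, which lactonises to 25 as in step 13; C14 is then under substrate control only, so epimers may need separation at 25. No new compound is made.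

## Further compounds

F0 | step 12 | none | none
F1 | step 14 | C16 aldehyde, (2S,3S,4S)-2-{(R)-[(4-methoxyphenyl)methoxy](R*)methyl}-4-methyl-5-oxo-4-(trimethylsilyloxy)oxolane-3-carbaldehyde | C/C(=C\CC[C@@H](C)[C@H]1CC[C@@](C)(O1)[C@H](OCc1ccc(OC)cc1)[C@H]1OC(=O)[C@@](C)(O[Si](C)(C)C)[C@H]1C=O)CS(=O)(=O)c1ccccc1
F2 | step 14 | macrocyclic β-hydroxy sulfone, 16-hydroxy (in place of the ketone) analogue of 27 (C16 and C17 epimers) | C/C1=C\CC[C@@H](C)[C@H]2CC[C@@](C)(O2)[C@H](OCc3ccc(OC)cc3)[C@H]2OC(=O)[C@@](C)(O[Si](C)(C)C)[C@H]2C(O)C1S(=O)(=O)c1ccccc1
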